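## Retrosynthetic overview

1. Target 17 ⇐ desilylation of 16 ⇐ acetylation of the bridgehead tertiary alcohol of furofuran 15.
2. 15 ⇐ pentaol 13 by double 5-exo-tet etherification (both tetrahydrofuran rings closed together, last); 13 ⇐ LiAlH4 reduction of hydroxy dilactone 12.
3. 12 ⇐ hydroxy lactone 9 + aldehyde 2: dianion aldol, then lactonisation onto the ethyl ester (second, temporary lactone; sets C5 and C6).
4. 9 ⇐ bromoacetate α-keto ester 7: key ring closure, an intramolecular Reformatsky-type aldol of the zinc ester enolate onto the keto ester (first ring; C1 set from C2).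
5. 7 ⇐ aldehyde 2 + ethyl diazoacetate 3 (catalytic asymmetric aldol, sets C2) + bromoacetyl bromide 5. Ring order: lactone A → lactone B → both opened → both THF rings.

Assumption: the ProPhenol antipode written in step 2 is the one that gives the (3R)-alcohol 4; if the sense of induction is the reverse, the other antipode is used and nothing else changes.

Atom labels C1–C8 in the "Why" lines are the 3,7-dioxabicyclo[3.3.0]octane positions of the target.

## Route

Step 1
Reactants: 1 vanillin (4-hydroxy-3-methoxybenzaldehyde)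
Product: 2 3-methoxy-4-(triisopropylsilyloxy)benzaldehyde
Conditions: TIPSCl, imidazole, DMF, rt
Reagents that add atoms: triisopropylsilyl chloride (TIPSCl), CC(C)[Si](Cl)(C(C)C)C(C)C
Why: Imidazole-promoted O-silylation gives an aryl TIPS ether that is stable to base, zinc, hydride and sulfonylation and is removed by fluoride at the end without touching the benzylic C–O bonds.

Step 2
Reactants: 2 3-methoxy-4-(triisopropylsilyloxy)benzaldehyde; 3 ethyl diazoacetate
Product: 4 ethyl (3R)-2-diazo-3-hydroxy-3-[3-methoxy-4-(triisopropylsilyloxy)phenyl]propanoate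
Conditions: Bu2Mg (10 mol %), (S,S)-ProPhenol (5 mol %), cis-cyclopentane-1,2-diol (5 mol %), THF, −20 °C
Reagents that add atoms: none
Why: Mg–ProPhenol-catalysed direct asymmetric aldol addition of ethyl diazoacetate to the aromatic aldehyde; the chiral dinuclear Mg complex selects the aldehyde face and sets the benzylic carbinol (C2 of the target) as R.

Step 3
Reactants: 4 ethyl (3R)-2-diazo-3-hydroxy-3-[3-methoxy-4-(triisopropylsilyloxy)phenyl]propanoate; 5 bromoacetyl bromide
Product: 6 ethyl (3R)-3-(2-bromoacetoxy)-2-diazo-3-[3-methoxy-4-(triisopropylsilyloxy)phenyl]propanoate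
Conditions: pyridine, CH2Cl2, −40 → 0 °C
Reagents that add atoms: none
Why: O-acylation of the secondary benzylic alcohol with the acid bromide, with pyridine scavenging HBr so that the acid-labile diazo ester survives; the stereocentre is not touched.

Step 4
Reactants: 6 ethyl (3R)-3-(2-bromoacetoxy)-2-diazo-3-[3-methoxy-4-(triisopropylsilyloxy)phenyl]propanoate
Product: 7 ethyl (3R)-3-(2-bromoacetoxy)-3-[3-methoxy-4-(triisopropylsilyloxy)phenyl]-2-oxopropanoate
Conditions: DMDO (1.2 equiv), acetone, 0 °C; evaporate, dry azeotropically, use at once without chromatography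
Reagents that add atoms: dimethyldioxirane (DMDO), CC1(C)OO1
Why: Dimethyldioxirane oxidation of the α-diazo ester to the vicinal keto ester with loss of N2 under neutral conditions, which keeps the enolisable benzylic stereocentre intact.

Step 5
Reactants: 7 ethyl (3R)-3-(2-bromoacetoxy)-3-[3-methoxy-4-(triisopropylsilyloxy)phenyl]-2-oxopropanoate
Product: 9 ethyl (2R,3R)-3-hydroxy-2-[3-methoxy-4-(triisopropylsilyloxy)phenyl]-5-oxooxolane-3-carboxylate, via bromozinc ester enolate 8 (not isolated)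
Conditions: Zn–Cu couple (activated Zn), THF (0.02 M), 0 °C → rt; then H2O (pH 7 buffer)
Reagents that add atoms: none
Why: Zinc insertion into the C–Br bond makes the ester enolate regiospecifically and without base, and it adds to the very electrophilic keto carbonyl in an intramolecular Reformatsky-type aldol (5-membered lactone); the bulkier CO2Et takes the position trans to the aryl group in the cyclic transition state, so the new tertiary carbinol has OH cis to aryl.

Step 6
Reactants: 9 ethyl (2R,3R)-3-hydroxy-2-[3-methoxy-4-(triisopropylsilyloxy)phenyl]-5-oxooxolane-3-carboxylate; 2 3-methoxy-4-(triisopropylsilyloxy)benzaldehyde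
Product: 12 (1R,2R,5R,6S)-1-hydroxy-2,6-bis[3-methoxy-4-(triisopropylsilyloxy)phenyl]-3,7-dioxabicyclo[3.3.0]octane-4,8-dione, via dilithium lactone dianion 10 (not isolated), via dilithium aldolate 11 (not isolated)
Conditions: LDA (2.2 equiv), THF, −78 °C; then 2 (1.2 equiv), −78 → −20 °C; AcOH quench
Reagents that add atoms: none
Why: Fráter–Seebach-type dianion aldol followed by lactonisation: the aldehyde adds to the lactone enolate anti to the lithium alkoxide and the aryl group (syn to CO2Et), and only that aldolate can close onto the ethyl ester, which fixes the cis ring fusion at C5; the aldol is reversible at −20 °C and the aryl group is expected to take the exo position of the new lactone (C6), the minor endo isomer being removed by chromatography.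

Step 7
Reactants: 12 (1R,2R,5R,6S)-1-hydroxy-2,6-bis[3-methoxy-4-(triisopropylsilyloxy)phenyl]-3,7-dioxabicyclo[3.3.0]octane-4,8-dione
Product: 13 (1R,2S,3R,4S)-2,3-bis(hydroxymethyl)-1,4-bis[3-methoxy-4-(triisopropylsilyloxy)phenyl]butane-1,2,4-triol
Conditions: LiAlH4, THF, 0 °C → rt; H2O/NaOH work-up
Reagents that add atoms: none
Why: Hydride reduction of both γ-lactones to 1,4-diols; no stereocentre is involved and aryl TIPS ethers tolerate LiAlH4 at this temperature.

Step 8
Reactants: 13 (1R,2S,3R,4S)-2,3-bis(hydroxymethyl)-1,4-bis[3-methoxy-4-(triisopropylsilyloxy)phenyl]butane-1,2,4-triol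
Product: 15 (1S,2R,5R,6S)-2,6-bis[3-methoxy-4-(triisopropylsilyloxy)phenyl]-3,7-dioxabicyclo[3.3.0]octan-1-ol, via primary bis-mesylate 14 (not isolated)
Conditions: MsCl (2.2 equiv), pyridine, 0 °C; then 40 °C
Reagents that add atoms: none
Why: Selective sulfonylation of the two primary hydroxyls, then double 5-exo-tet intramolecular Williamson etherification by the two benzylic hydroxyls; substitution occurs only at CH2, so all four stereocentres are retained and the cis-fused furofuran forms.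

Step 9
Reactants: 15 (1S,2R,5R,6S)-2,6-bis[3-methoxy-4-(triisopropylsilyloxy)phenyl]-3,7-dioxabicyclo[3.3.0]octan-1-ol
Product: 16 (1S,2R,5R,6S)-2,6-bis[3-methoxy-4-(triisopropylsilyloxy)phenyl]-3,7-dioxabicyclo[3.3.0]octan-1-yl acetate
Conditions: Ac2O, DMAP, Et3N, CH2Cl2, 40 °C
Reagents that add atoms: acetic anhydride, CC(=O)OC(C)=O
Why: DMAP-catalysed acylation of the only free hydroxyl, the tertiary bridgehead alcohol, under non-acidic conditions that do not epimerise the benzylic ethers.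

Step 10
Reactants: 16 (1S,2R,5R,6S)-2,6-bis[3-methoxy-4-(triisopropylsilyloxy)phenyl]-3,7-dioxabicyclo[3.3.0]octan-1-yl acetate
Product: 17 1-acetoxypinoresinol, (1S,2R,5R,6S)-2,6-bis(4-hydroxy-3-methoxyphenyl)-3,7-dioxabicyclo[3.3.0]octan-1-yl acetate
Conditions: TBAF (2.2 equiv), AcOH (2.2 equiv), THF, 0 °C
Reagents that add atoms: none
Why: Fluoride cleavage of both aryl silyl ethers, buffered with acetic acid so the phenoxides are protonated at once and the tertiary acetate and the benzylic ethers stay intact.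

## Compound list

1 | vanillin (4-hydroxy-3-methoxybenzaldehyde) | COc1cc(C=O)ccc1O | starting material
2 | 3-methoxy-4-(triisopropylsilyloxy)benzaldehyde | COc1cc(C=O)ccc1O[Si](C(C)C)(C(C)C)C(C)C | intermediate
3 | ethyl diazoacetate | CCOC(=O)C=[N+]=[N-] | starting material
4 | ethyl (3R)-2-diazo-3-hydroxy-3-[3-methoxy-4-(triisopropylsilyloxy)phenyl]propanoate | CCOC(=O)C(=[N+]=[N-])[C@@H](c1ccc(O[Si](C(C)C)(C(C)C)C(C)C)c(OC)c1)O | intermediate
5 | bromoacetyl bromide | BrCC(Br)=O | starting material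
6 | ethyl (3R)-3-(2-bromoacetoxy)-2-diazo-3-[3-methoxy-4-(triisopropylsilyloxy)phenyl]propanoate | CCOC(=O)C(=[N+]=[N-])[C@@H](c1ccc(O[Si](C(C)C)(C(C)C)C(C)C)c(OC)c1)OC(=O)CBr | intermediate
7 | ethyl (3R)-3-(2-bromoacetoxy)-3-[3-methoxy-4-(triisopropylsilyloxy)phenyl]-2-oxopropanoate | CCOC(=O)C(=O)[C@@H](c1ccc(O[Si](C(C)C)(C(C)C)C(C)C)c(OC)c1)OC(=O)CBr | intermediate
8 | bromozinc ester enolate of 7, drawn C-bound (not isolated) | CCOC(=O)C(=O)[C@@H](c1ccc(O[Si](C(C)C)(C(C)C)C(C)C)c(OC)c1)OC(=O)C[Zn]Br | intermediate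
9 | ethyl (2R,3R)-3-hydroxy-2-[3-methoxy-4-(triisopropylsilyloxy)phenyl]-5-oxooxolane-3-carboxylate | CCOC(=O)[C@@]1(O)CC(=O)O[C@@H]1c1ccc(O[Si](C(C)C)(C(C)C)C(C)C)c(OC)c1 | intermediate
10 | dilithium alkoxide/lactone enolate (dianion) of 9 (not isolated) | CCOC(=O)[C@@]1([O-])C=C([O-])O[C@@H]1c1ccc(O[Si](C(C)C)(C(C)C)C(C)C)c(OC)c1.[Li+].[Li+] | intermediate
11 | dilithium aldolate of 9 with 2, C4 arm syn to CO2Et (not isolated) | CCOC(=O)[C@@]1([O-])[C@@H]([C@H]([O-])c2ccc(O[Si](C(C)C)(C(C)C)C(C)C)c(OC)c2)C(=O)O[C@@H]1c3ccc(O[Si](C(C)C)(C(C)C)C(C)C)c(OC)c3.[Li+].[Li+] | intermediate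
12 | (1R,2R,5R,6S)-1-hydroxy-2,6-bis[3-methoxy-4-(triisopropylsilyloxy)phenyl]-3,7-dioxabicyclo[3.3.0]octane-4,8-dione | COc1cc([C@H]2OC(=O)[C@]3(O)[C@@H](c4ccc(O[Si](C(C)C)(C(C)C)C(C)C)c(OC)c4)OC(=O)[C@H]23)ccc1O[Si](C(C)C)(C(C)C)C(C)C | intermediate
13 | (1R,2S,3R,4S)-2,3-bis(hydroxymethyl)-1,4-bis[3-methoxy-4-(triisopropylsilyloxy)phenyl]butane-1,2,4-triol | COc1cc([C@@H](O)[C@@H](CO)[C@](O)(CO)[C@H](O)c2ccc(O[Si](C(C)C)(C(C)C)C(C)C)c(OC)c2)ccc1O[Si](C(C)C)(C(C)C)C(C)C | intermediate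
14 | (1R,2S,3R,4S)-2,3-bis[(methylsulfonyloxy)methyl]-1,4-bis[3-methoxy-4-(triisopropylsilyloxy)phenyl]butane-1,2,4-triol (not isolated) | COc1cc([C@@H](O)[C@@H](COS(C)(=O)=O)[C@](O)(COS(C)(=O)=O)[C@H](O)c2ccc(O[Si](C(C)C)(C(C)C)C(C)C)c(OC)c2)ccc1O[Si](C(C)C)(C(C)C)C(C)C | intermediate
15 | (1S,2R,5R,6S)-2,6-bis[3-methoxy-4-(triisopropylsilyloxy)phenyl]-3,7-dioxabicyclo[3.3.0]octan-1-ol | COc1cc([C@H]2OC[C@]3(O)[C@@H](c4ccc(O[Si](C(C)C)(C(C)C)C(C)C)c(OC)c4)OC[C@H]23)ccc1O[Si](C(C)C)(C(C)C)C(C)C | intermediate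
16 | (1S,2R,5R,6S)-2,6-bis[3-methoxy-4-(triisopropylsilyloxy)phenyl]-3,7-dioxabicyclo[3.3.0]octan-1-yl acetate | COc1cc([C@H]2OC[C@]3(OC(C)=O)[C@@H](c4ccc(O[Si](C(C)C)(C(C)C)C(C)C)c(OC)c4)OC[C@H]23)ccc1O[Si](C(C)C)(C(C)C)C(C)C | intermediate
17 | 1-acetoxypinoresinol, (1S,2R,5R,6S)-2,6-bis(4-hydroxy-3-methoxyphenyl)-3,7-dioxabicyclo[3.3.0]octan-1-yl acetate | COc1cc([C@H]2OC[C@]3(OC(C)=O)[C@@H](c4ccc(O)c(OC)c4)OC[C@H]23)ccc1O | target

## Step count and risks

Total step count: 10.

Longest linear sequence: 10 steps (1 → 2 → 4 → 6 → 7 → 9 → 12 → 13 → 15 → 16 → 17). Aldehyde 2 is used twice: with 3 in step 2, and as the second aryl fragment joined to lactone 9 in step 6.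

The three steps most likely to fail:

**Step 5** (zinc enolate formation beside a reducible α-keto ester whose benzylic C–H is enolisable). The fallback sets out from 4 and comes back at 9; it makes the nucleophile by soft enolisation of a malonate instead of by reduction of a bromide. Alcohol 4 is esterified with allyl hydrogen malonate (DCC, cat. DMAP, CH2Cl2, 0 °C) to the mixed malonate ethyl (3R)-3-{[3-(allyloxy)-3-oxopropanoyl]oxy}-2-diazo-3-[3-methoxy-4-(triisopropylsilyloxy)phenyl]propanoate F1. DMDO (acetone, 0 °C) gives the keto ester ethyl (3R)-3-{[3-(allyloxy)-3-oxopropanoyl]oxy}-3-[3-methoxy-4-(triisopropylsilyloxy)phenyl]-2-oxopropanoate F2. MgBr2·OEt2 and i-Pr2NEt (CH2Cl2, −20 °C) then close the same ring by intramolecular aldol addition of the magnesium malonate to the keto carbonyl, giving 4-allyl 3-ethyl (2R,3R)-3-hydroxy-2-[3-methoxy-4-(triisopropylsilyloxy)phenyl]-5-oxooxolane-3,4-dicarboxylate F3 (mixture at C4). Pd(PPh3)4 and morpholine (THF, rt) remove the allyl group, and warming to 60 °C decarboxylates the malonic half acid to 9.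

**Step 6** (face selectivity at the enolate carbon and exo/endo selectivity at the new benzylic carbinol). The fallback sets out from 9 and comes back at 15; it closes ring B by a stereoconvergent SN1 etherification instead of relying on the aldol for C6. The dianion aldol with 2 is run at −78 °C and quenched cold to give ethyl (2R,3R,4R)-3-hydroxy-4-{hydroxy[3-methoxy-4-(triisopropylsilyloxy)phenyl]methyl}-2-[3-methoxy-4-(triisopropylsilyloxy)phenyl]-5-oxooxolane-3-carboxylate F4 as both carbinol epimers. LiAlH4 (THF, 0 °C) gives (1R,2S,3R,4RS)-2,3-bis(hydroxymethyl)-1,4-bis[3-methoxy-4-(triisopropylsilyloxy)phenyl]butane-1,2,4-triol F5. Catalytic CSA (CH2Cl2, 0 °C) ionises the C4 benzylic alcohol, which has no β-oxygen, and the primary hydroxyl of the CH2OH on C2 traps the cation trans to the neighbouring CH2OH. This gives (3S,4R,5S)-3-{(R)-hydroxy[3-methoxy-4-(triisopropylsilyloxy)phenyl]methyl}-4-(hydroxymethyl)-5-[3-methoxy-4-(triisopropylsilyloxy)phenyl]oxolan-3-ol F6. Mitsunobu cyclodehydration (PPh3, DIAD, THF, 0 °C) of the remaining primary/benzylic 1,4-diol closes the second ring with retention at the benzylic carbon and rejoins the route at 15.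

**Step 8** (chemoselective bis-mesylation of a pentaol with two electron-rich benzylic alcohols, and possible epoxide formation from the tertiary alcohol). The fallback sets out from 12 and comes back at 15; it never opens the rings. DIBAL-H (CH2Cl2, −78 °C) reduces both lactones of 12 to the bis-lactol (1R,2R,5R,6S)-2,6-bis[3-methoxy-4-(triisopropylsilyloxy)phenyl]-3,7-dioxabicyclo[3.3.0]octane-1,4,8-triol F7 (lactol anomers). Ionic hydrogenation (Et3SiH, BF3·OEt2, CH2Cl2, −78 → −40 °C) removes both anomeric hydroxyls through the oxocarbenium ions and gives 15 directly.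

## Further compounds

F1 | step 5 | ethyl (3R)-3-{[3-(allyloxy)-3-oxopropanoyl]oxy}-2-diazo-3-[3-methoxy-4-(triisopropylsilyloxy)phenyl]propanoate | CCOC(=O)C(=[N+]=[N-])[C@@H](c1ccc(O[Si](C(C)C)(C(C)C)C(C)C)c(OC)c1)OC(=O)CC(=O)OCC=C
F2 | step 5 | ethyl (3R)-3-{[3-(allyloxy)-3-oxopropanoyl]oxy}-3-[3-methoxy-4-(triisopropylsilyloxy)phenyl]-2-oxopropanoate | CCOC(=O)C(=O)[C@@H](c1ccc(O[Si](C(C)C)(C(C)C)C(C)C)c(OC)c1)OC(=O)CC(=O)OCC=C
F3 | step 5 | 4-allyl 3-ethyl (2R,3R)-3-hydroxy-2-[3-methoxy-4-(triisopropylsilyloxy)phenyl]-5-oxooxolane-3,4-dicarboxylate (mixture at C4) | CCOC(=O)[C@@]1(O)C(C(=O)OCC=C)C(=O)O[C@@H]1c1ccc(O[Si](C(C)C)(C(C)C)C(C)C)c(OC)c1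
F4 | step 6 | ethyl (2R,3R,4R)-3-hydroxy-4-{hydroxy[3-methoxy-4-(triisopropylsilyloxy)phenyl]methyl}-2-[3-methoxy-4-(triisopropylsilyloxy)phenyl]-5-oxooxolane-3-carboxylate (both carbinol epimers) | CCOC(=O)[C@@]1(O)[C@@H](C(O)c2ccc(O[Si](C(C)C)(C(C)C)C(C)C)c(OC)c2)C(=O)O[C@@H]1c1ccc(O[Si](C(C)C)(C(C)C)C(C)C)c(OC)c1
F5 | step 6 | (1R,2S,3R,4RS)-2,3-bis(hydroxymethyl)-1,4-bis[3-methoxy-4-(triisopropylsilyloxy)phenyl]butane-1,2,4-triol | COc1cc(C(O)[C@@H](CO)[C@](O)(CO)[C@H](O)c2ccc(O[Si](C(C)C)(C(C)C)C(C)C)c(OC)c2)ccc1O[Si](C(C)C)(C(C)C)C(C)C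
F6 | step 6 | (3S,4R,5S)-3-{(R)-hydroxy[3-methoxy-4-(triisopropylsilyloxy)phenyl]methyl}-4-(hydroxymethyl)-5-[3-methoxy-4-(triisopropylsilyloxy)phenyl]oxolan-3-ol | COc1cc([C@H]2OC[C@](O)([C@H](O)c3ccc(O[Si](C(C)C)(C(C)C)C(C)C)c(OC)c3)[C@@H]2CO)ccc1O[Si](C(C)C)(C(C)C)C(C)C
F7 | step 8 | (1R,2R,5R,6S)-2,6-bis[3-methoxy-4-(triisopropylsilyloxy)phenyl]-3,7-dioxabicyclo[3.3.0]octane-1,4,8-triol (lactol anomers) | COc1cc([C@H]2OC(O)[C@]3(O)[C@@H](c4ccc(O[Si](C(C)C)(C(C)C)C(C)C)c(OC)c4)OC(O)[C@H]23)ccc1O[Si](C(C)C)(C(C)C)C(C)C
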